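Set the loss of target against the loss of substrate before you trust a yield.

| setting | winter | midnight | spring | north-west | north | north-east | east |
|---|---|---|---|---|---|---|---|
| substrate | 38 mM | 38 mM | 19 mM | 38 mM | 38 mM | 38 mM | 38 mM |
| partner | 95 mM | 95 mM | 95 mM | 95.0 mM | 95.0 mM | 95.0 mM | 95.0 mM |
| initiator | 0.64 mM | 1.4 mM | 0.95 mM | 0.95 mM | 0.95 mM | 0.95 mM | 0.95 mM |
| temperature | 72 °C | 100 °C | 72 °C | 75 °C | 60 °C | 110 °C | 90 °C |
| remark | run made earlier | run made earlier | run made earlier |  |  |  |  |
| time |  |  |  | 8.0 h | 8.0 h | 8.0 h | 8.0 h |

| run | time / h | target / % | substrate / % |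
|---|---|---|---|
| winter | 1.50 | 4 | 98 |
| winter | 4.00 | 13 | 87 |
| winter | 8.00 | 30 | 69 |
| winter | 12.0 | 42 | 55 |
| midnight | 0.417 | 19 | 80 |
| midnight | 1.00 | 39 | 56 |
| midnight | 2.00 | 64 | 26 |
| midnight | 3.00 | 72 | 11 |
| spring | 1.50 | 8 | 91 |
| spring | 4.00 | 27 | 67 |
| spring | 8.00 | 49 | 50 |
| spring | 12.0 | 61 | 31 |

(scatter of a reading: 2 percentage points)

- the flasks by amount of target, in percent of the substrate charged, highest first, at 8.0 h (north-west / north / north-east / east)
- the same order at 30 h (north-west / north / north-east / east)
- the amount of target, in percent of the substrate charged of the flask you put first, at 8.0 h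
- the amount of target, in percent of the substrate charged of the flask you put last, at 8.0 h

1. My bench rule of thumb was that whatever has left the substrate stands as target. In the winter run at 12.0 h it held: 45.0 % had left and 42 % stood as target, a gap of 3 percentage points against a scatter of 2 points.

2. The midnight run showed the border. From 1.00 h to 3.00 h, target plus substrate fell from 95.0 % to 83.0 %, so I took the target to be going on further. I read two first-order constants there: k_s for substrate, 0.814 /h, and k_t for target, the gap gained per hour over the mean target, 0.103 /h.

3. Their ratio S = k_s/k_t, a selectivity factor, says how many times faster substrate goes than target; I read 7.91. For two first-order steps in series, time drops out: with f the fraction of substrate left, the target fraction is S/(S−1)·(f^(1/S) − f). With my reading of S this peaks at 74.1 % when f is 9.37 %, so on this formula the target falls as f goes lower.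

4. For east I interpolated k_s geometrically in temperature between the spring run, 0.0963 /h, and the midnight run, although their charges differ. That gave 0.380 /h, so I reckoned f at 4.79 % at 8.0 h, and carrying S over unchanged gave my estimate of 72.5 % of target.

5. The forecast ordered east > north-west > north-east > north at 8.0 h and north-west > north > east > north-east at 30 h, with 61 % on top and 15 % last, holding that “the target itself decays”. Its top stood lower than mine.

6. The simulation gave east > north-west > north-east > north and north-west > north > east > north-east, with 67.5 % and 14.6 %.

    substrate + second chain carrier → by-product + first chain carrier (k = 1.80 × 10⁵ /M/s, Ea = 24.0 kJ/mol)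
    substrate + initiating radical → capped initiator + first chain carrier (k = 1.10 × 10⁶ /M/s, Ea = 34.0 kJ/mol)
    initiator → 2 initiating radical (k = 0.00350 /h, Ea = 121 kJ/mol)
    partner + target → over-reaction product (k = 0.950 /M/h, Ea = 73.0 kJ/mol)
    partner + first chain carrier ⇌ target + second chain carrier (K = 0.910, k = 26000 /M/s, Ea = 23.0 kJ/mol, ΔH = 5.00 kJ/mol)
    2 first chain carrier → ended chains B (k = 9.30 × 10⁸ /M/s, Ea = 9.00 kJ/mol)
    2 second chain carrier → ended chains A (k = 1.50 × 10⁹ /M/s, Ea = 11.0 kJ/mol)
    (constants at 90 °C)

East held 9.19 % of substrate at 8.00 h, and the formula with S on that fraction gives 74.1 % against 67.5 % of target. The same flask as north run at 85 °C held 22.6 % of substrate at 8.00 h. On that fraction the formula gives 69.0 %, and that flask held 62.3 % of target and 15.0 % of over-reaction product.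

Readings and results stem from a simulated flask for substances that don't exist, noise included.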